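**Retrosynthetic overview**

1. Target 27 ⇐ C15 alcohol oxidation, C19–O acylation with (R)-2-methylbutanoic acid, C19 ester reduction, C3 deoxygenation and C4 methylation ⇐ bicyclic β-keto ester 17.
2. 17 ⇐ key step: in bicyclo[3.1.0]hexan-2-one 16 the bond C4–C10 is cut and C9–C10 is made, so the cyclopentanone (C3, C4, C10, C1, C2) takes in C5 and becomes ring A while ring B closes onto an allylsilane.
3. 16 ⇐ intramolecular cyclopropanation of the acyclic α-diazo-β-keto ester 15 (carbene C4 onto the (E)-C5=C10 alkene). Ring order: three- and five-membered rings first (step 10), then ring B together with the growth of the five-membered ring to ring A (step 11).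
4. 15 ⇐ two Johnson–Claisen homologations (C8=C9, then C5=C10) from (R)-citronellol (C9, C11–C16, sets C13), a 2-bromoallylsilane (C7, C8, C17) and acetate units.
5. Enabling feature: in ring A, C4 (carrying C3 and C19 at carbonyl level, an acceptor) and the methyl-bearing quaternary C10 (a tertiary cation site) are 1,3-related through C5, so C4/C5/C10 can be tied as a cyclopropane whose C4–C10 bond is a donor–acceptor σ-bond; in ring B the exocyclic C8=C17 methylene is the footprint of an allylsilane terminator.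

Key step: step 11

Remark: labdane numbering is used for skeletal atoms; the target is read as (4R,5S,9R,10S,13R)-19-{[(2R)-2-methylbutanoyl]oxy}labd-8(17)-en-15-oic acid (ent-labdane series; C19 cis to the C10 methyl); compounds 1, 5 and 23 and both antipodes of the bis(oxazoline) ligand are taken as commercial.

**Route**

Step 1
Reactants: 1 (R)-citronellol
Product: 2 tert-butyl{[(3R)-3,7-dimethyloct-6-en-1-yl]oxy}diphenylsilane
Conditions: TBDPSCl, imidazole, DMF, 0 °C → rt
Reagents that add atoms: tert-butylchlorodiphenylsilane, CC(C)(C)[Si](Cl)(c1ccccc1)c1ccccc1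
Why: Silylation of the only hydroxyl group (silyl ether protection) touches no stereocentre, and the bulky silyl ether is chosen because it has to survive ozone, Grignard reagents, hot weak acid, SnCl4 at low temperature, hydrides and tin hydride before its removal in step 18.

Step 2
Reactants: 2 tert-butyl{[(3R)-3,7-dimethyloct-6-en-1-yl]oxy}diphenylsilane
Product: 4 (4R)-6-[(tert-butyldiphenylsilyl)oxy]-4-methylhexanal, via secondary ozonide 3 (not isolated)
Conditions: O3, CH2Cl2, −78 °C; then PPh3, −78 °C → rt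
Reagents that add atoms: ozone, O=[O+][O-]
Why: Ozonolysis with reductive work-up cleaves the only alkene to the C9 aldehyde and acetone, the remote C13 stereocentre being untouched.

Step 3
Reactants: 4 (4R)-6-[(tert-butyldiphenylsilyl)oxy]-4-methylhexanal; 5 (2-bromoprop-2-en-1-yl)trimethylsilane
Product: 7 (6R)-8-[(tert-butyldiphenylsilyl)oxy]-6-methyl-2-[(trimethylsilyl)methyl]oct-1-en-3-ol (both C3 epimers), via Grignard reagent 6 (not isolated)
Conditions: 5, Mg, THF, rt; then 4, −78 → 0 °C
Reagents that add atoms: none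
Why: Grignard formation from the vinyl bromide and 1,2-addition to the aldehyde (Grignard addition) bring in C7, C8 and the C17 silylmethyl group as an intact 2-substituted allylsilane, and the carbinol centre at C9 is formed without control, which does not matter because it becomes sp2 in step 4.

Step 4
Reactants: 7 (6R)-8-[(tert-butyldiphenylsilyl)oxy]-6-methyl-2-[(trimethylsilyl)methyl]oct-1-en-3-ol
Product: 9 ethyl (4Z,8R)-10-[(tert-butyldiphenylsilyl)oxy]-8-methyl-4-[(trimethylsilyl)methyl]dec-4-enoate, via ketene acetal 8 (not isolated)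
Conditions: MeC(OEt)3, EtCO2H (cat.), 140 °C, EtOH distilled off
Reagents that add atoms: triethyl orthoacetate, CCOC(C)(OCC)OCC
Why: Johnson–Claisen rearrangement through a chair transition state with the C11 chain equatorial should give the trisubstituted C8=C9 alkene with C7 trans to C11 (Z by the sequence rule because of silicon), the geometry that later fixes C9, and the weak acid is expected to leave the allylsilane intact.

Step 5
Reactants: 9 ethyl (4Z,8R)-10-[(tert-butyldiphenylsilyl)oxy]-8-methyl-4-[(trimethylsilyl)methyl]dec-4-enoate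
Product: 10 (4Z,8R)-10-[(tert-butyldiphenylsilyl)oxy]-8-methyl-4-[(trimethylsilyl)methyl]dec-4-enal
Conditions: i-Bu2AlH, CH2Cl2, −78 °C
Reagents that add atoms: none
Why: At −78 °C the tetrahedral aluminium hemiacetal formed from the ester and i-Bu2AlH is stable until work-up, so the reduction should stop at the aldehyde (partial ester reduction) while alkene, allylsilane and silyl ether are inert.

Step 6
Reactants: 10 (4Z,8R)-10-[(tert-butyldiphenylsilyl)oxy]-8-methyl-4-[(trimethylsilyl)methyl]dec-4-enal
Product: 11 (6Z,10R)-12-[(tert-butyldiphenylsilyl)oxy]-2,10-dimethyl-6-[(trimethylsilyl)methyl]dodeca-1,6-dien-3-ol (both C3 epimers)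
Conditions: CH2=C(CH3)MgBr, THF, −78 → 0 °C
Reagents that add atoms: isopropenylmagnesium bromide, C=C(C)[Mg]Br
Why: Grignard addition to the aldehyde installs C10, C1 and the C20 methyl group, and the new carbinol centre C5 is formed as both epimers, which is irrelevant because it is erased in step 7.

Step 7
Reactants: 11 (6Z,10R)-12-[(tert-butyldiphenylsilyl)oxy]-2,10-dimethyl-6-[(trimethylsilyl)methyl]dodeca-1,6-dien-3-ol
Product: 13 ethyl (4E,8Z,12R)-14-[(tert-butyldiphenylsilyl)oxy]-4,12-dimethyl-8-[(trimethylsilyl)methyl]tetradeca-4,8-dienoate, via ketene acetal 12 (not isolated)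
Conditions: MeC(OEt)3, EtCO2H (cat.), 140 °C, EtOH distilled off
Reagents that add atoms: triethyl orthoacetate, CCOC(C)(OCC)OCC
Why: A second Johnson–Claisen rearrangement, again through a chair with the chain equatorial, should create the (E)-C5=C10 alkene that places the C20 methyl cis to C6 and adds C2 and C3.

Step 8
Reactants: 13 ethyl (4E,8Z,12R)-14-[(tert-butyldiphenylsilyl)oxy]-4,12-dimethyl-8-[(trimethylsilyl)methyl]tetradeca-4,8-dienoate
Product: 14 methyl (6E,10Z,14R)-16-[(tert-butyldiphenylsilyl)oxy]-6,14-dimethyl-3-oxo-10-[(trimethylsilyl)methyl]hexadeca-6,10-dienoate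
Conditions: MeOAc, LiN(i-Pr)2 (3 equiv each), THF, −78 °C; then 13, −78 → −20 °C
Reagents that add atoms: methyl acetate, CC(=O)OC
Why: Crossed Claisen condensation of the ethyl ester with excess lithium enolate of methyl acetate should give the β-keto ester (C4 and C19 added), the equilibrium being pulled by deprotonation of the product, and no stereocentre is formed.

Step 9
Reactants: 14 methyl (6E,10Z,14R)-16-[(tert-butyldiphenylsilyl)oxy]-6,14-dimethyl-3-oxo-10-[(trimethylsilyl)methyl]hexadeca-6,10-dienoate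
Product: 15 methyl (6E,10Z,14R)-2-diazo-16-[(tert-butyldiphenylsilyl)oxy]-6,14-dimethyl-3-oxo-10-[(trimethylsilyl)methyl]hexadeca-6,10-dienoate
Conditions: 4-acetamidobenzenesulfonyl azide, Et3N, MeCN, 0 °C → rt
Reagents that add atoms: 4-acetamidobenzenesulfonyl azide, CC(=O)Nc1ccc(cc1)S(=O)(=O)N=[N+]=[N-]
Why: Regitz diazo transfer to the doubly activated methylene C4 under mild amine base is reliable for β-keto esters and does not touch the allylsilane or the alkenes.

Step 10
Reactants: 15 methyl (6E,10Z,14R)-2-diazo-16-[(tert-butyldiphenylsilyl)oxy]-6,14-dimethyl-3-oxo-10-[(trimethylsilyl)methyl]hexadeca-6,10-dienoate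
Product: 16 methyl (1S,5S,6S)-6-{(3Z,7R)-9-[(tert-butyldiphenylsilyl)oxy]-7-methyl-3-[(trimethylsilyl)methyl]non-3-en-1-yl}-5-methyl-2-oxobicyclo[3.1.0]hexane-1-carboxylate
Conditions: Cu(MeCN)4PF6 (10 mol %), 2,2'-(propane-2,2-diyl)bis[(4S)-4-tert-butyl-4,5-dihydro-1,3-oxazole] (12 mol %), toluene, 50 °C, slow addition of 15
Reagents that add atoms: none
Why: The monovalent copper–bis(oxazoline) complex should turn the diazo group into an electrophilic copper carbene at C4 that adds to the proximal (E)-C5=C10 alkene through the favoured five-atom tether (intramolecular cyclopropanation, the remote allylsilane being out of reach), the addition being syn-stereospecific so that the C10 methyl and the C6 chain stay cis, while the chiral ligand selects the alkene face and thereby the absolute configuration of C4, C5 and C10 (the ligand antipode that delivers the 1S,5S,6S isomer is to be fixed in a scouting run).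

Step 11
Reactants: 16 methyl (1S,5S,6S)-6-{(3Z,7R)-9-[(tert-butyldiphenylsilyl)oxy]-7-methyl-3-[(trimethylsilyl)methyl]non-3-en-1-yl}-5-methyl-2-oxobicyclo[3.1.0]hexane-1-carboxylate
Product: 17 methyl (5R,9R,10R,13R)-15-[(tert-butyldiphenylsilyl)oxy]-3-oxolabd-8(17)-en-19-oate (trans-decalin; C4 epimers and enol)
Conditions: SnCl4 (1.2 equiv), 2,6-di-tert-butyl-4-methylpyridine (0.2 equiv), CH2Cl2, −78 → −40 °C
Reagents that add atoms: none
Why: SnCl4 chelates the β-keto ester of 16 and heterolyses the cyclopropane bond C4–C10 that is shared with the cyclopentanone (C4 leaves as a tin enolate, C10 becomes a methyl-stabilised tertiary cation), which enlarges the five-membered ketone ring to the six-membered ring A; the tethered allylsilane attacks C10 through C9, and loss of the silyl group from the β-silyl cation at C8 gives the exocyclic C8=C17 alkene. The closest known reaction type is the acid-promoted opening of acylcyclopropanes with olefin participation, shown for 5-methyl-6-alkenylbicyclo[3.1.0]hexan-2-ones, combined with allylsilane (Hosomi–Sakurai type) termination of a cation–olefin cyclization. Ring B closes in a 6-endo-trig mode through a chair transition state, whereas ring A is not closed but grows from five to six members when C5 is inserted between C4 and C10. C10 is set by inversion, the nucleophile entering anti to the departing C4, so that the configuration of C5 kept from step 10 is relayed to a trans ring fusion; C9 is set by the chair with the C11 chain equatorial, which the Z-allylsilane geometry enforces; C4 remains enolisable and is fixed in step 12. The step needs cleavage of C4–C10 and not of C4–C5, and ring closure before proton loss: the first is secured by the tertiary, methyl-bearing C10 against the secondary C5 and by the two carbonyl groups on C4 (the freely rotating ester can overlap with either cyclopropane bond), the second by the high nucleophilicity of the allylsilane, the low temperature and a hindered base that removes HCl.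

Step 12
Reactants: 17 methyl (5R,9R,10R,13R)-15-[(tert-butyldiphenylsilyl)oxy]-3-oxolabd-8(17)-en-19-oate
Product: 18 methyl (4S,5S,9R,10S,13R)-15-[(tert-butyldiphenylsilyl)oxy]-3-oxolabd-8(17)-en-19-oate (C4 now quaternary: CH3 equatorial; CO2Me axial)
Conditions: MeI, K2CO3, acetone, reflux
Reagents that add atoms: iodomethane, CI
Why: C-Alkylation of the β-keto ester enolate with the soft electrophile MeI should take place at C4 from the ring face opposite the axial C10 methyl group, which blocks the other face through a 1,3-diaxial contact, so that the new methyl (C18) becomes equatorial and the ester (C19) axial and cis to the C10 methyl as in the target.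

Step 13
Reactants: 18 methyl (4S,5S,9R,10S,13R)-15-[(tert-butyldiphenylsilyl)oxy]-3-oxolabd-8(17)-en-19-oate
Product: 19 methyl (4S,5S,9R,10S,13R)-15-[(tert-butyldiphenylsilyl)oxy]-3-hydroxylabd-8(17)-en-19-oate (C3 epimers)
Conditions: NaBH4, MeOH, 0 °C
Reagents that add atoms: none
Why: NaBH4 reduces the ketone and leaves the hindered methyl ester (chemoselective carbonyl reduction), and although axial hydride delivery to give mainly the equatorial alcohol is expected, the configuration of C3 is irrelevant because this centre is removed in step 15.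

Step 14
Reactants: 19 methyl (4S,5S,9R,10S,13R)-15-[(tert-butyldiphenylsilyl)oxy]-3-hydroxylabd-8(17)-en-19-oate
Product: 20 methyl (4S,5S,9R,10S,13R)-15-[(tert-butyldiphenylsilyl)oxy]-3-[(1H-imidazol-1-ylcarbonothioyl)oxy]labd-8(17)-en-19-oate
Conditions: 1,1'-thiocarbonyldiimidazole, DMAP (cat.), ClCH2CH2Cl, 70 °C
Reagents that add atoms: 1,1'-thiocarbonyldiimidazole, S=C(n1ccnc1)n1ccnc1
Why: Acylation of the secondary alcohol with thiocarbonyldiimidazole gives the thiocarbonyl derivative needed for Barton–McCombie deoxygenation, and since C4 carries no hydrogen neither elimination nor epimerisation can occur.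

Step 15
Reactants: 20 methyl (4S,5S,9R,10S,13R)-15-[(tert-butyldiphenylsilyl)oxy]-3-[(1H-imidazol-1-ylcarbonothioyl)oxy]labd-8(17)-en-19-oate
Product: 21 methyl (4R,5S,9R,10S,13R)-15-[(tert-butyldiphenylsilyl)oxy]labd-8(17)-en-19-oate
Conditions: Bu3SnH, AIBN (cat.), toluene, 100 °C
Reagents that add atoms: none
Why: In this Barton–McCombie deoxygenation the tributyltin radical adds to sulfur, the C3–O bond breaks to a secondary radical and Bu3SnH should reduce it faster than it can rearrange or reach the distant C8=C17 alkene, no stereocentre being formed or touched.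

Step 16
Reactants: 21 methyl (4R,5S,9R,10S,13R)-15-[(tert-butyldiphenylsilyl)oxy]labd-8(17)-en-19-oate
Product: 22 (4R,5S,9R,10S,13R)-15-[(tert-butyldiphenylsilyl)oxy]labd-8(17)-en-19-ol
Conditions: LiAlH4, THF, 0 °C → reflux
Reagents that add atoms: none
Why: LiAlH4 reduces the hindered axial neopentyl ester to the C19 primary alcohol (ester reduction), while the isolated alkene and the silyl ether are inert.

Step 17
Reactants: 22 (4R,5S,9R,10S,13R)-15-[(tert-butyldiphenylsilyl)oxy]labd-8(17)-en-19-ol; 23 (R)-2-methylbutanoic acid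
Product: 24 (4R,5S,9R,10S,13R)-15-[(tert-butyldiphenylsilyl)oxy]labd-8(17)-en-19-yl (2R)-2-methylbutanoate
Conditions: DCC, DMAP (cat.), CH2Cl2, 0 °C → rt
Reagents that add atoms: none
Why: Steglich esterification (carbodiimide activation with DMAP acyl transfer) acylates the only free hydroxyl group under conditions mild enough to keep the α-stereocentre of the acid.

Step 18
Reactants: 24 (4R,5S,9R,10S,13R)-15-[(tert-butyldiphenylsilyl)oxy]labd-8(17)-en-19-yl (2R)-2-methylbutanoate
Product: 25 (4R,5S,9R,10S,13R)-15-hydroxylabd-8(17)-en-19-yl (2R)-2-methylbutanoate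
Conditions: Bu4NF, AcOH (1:1), THF, rt
Reagents that add atoms: none
Why: Fluoride cleaves the silicon–oxygen bond (desilylation), and buffering with acetic acid protects the ester and its α-stereocentre from base and the exocyclic alkene from acid.

Step 19
Reactants: 25 (4R,5S,9R,10S,13R)-15-hydroxylabd-8(17)-en-19-yl (2R)-2-methylbutanoate
Product: 27 (4R,5S,9R,10S,13R)-19-{[(2R)-2-methylbutanoyl]oxy}labd-8(17)-en-15-oic acid (target), via aldehyde 26 (not isolated)
Conditions: TEMPO (cat.), PhI(OAc)2 (2.2 equiv), MeCN/H2O, rt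
Reagents that add atoms: water, O
Why: TEMPO-catalysed oxidation with PhI(OAc)2 should convert the primary alcohol into the aldehyde and, through its hydrate, into the carboxylic acid under near-neutral conditions that leave the exocyclic alkene, the ester and all stereocentres untouched (C14 next to the new carbonyl group is a CH2 group).

**Compound list**

1 | (R)-citronellol, (3R)-3,7-dimethyloct-6-en-1-ol | CC(C)=CCC[C@@H](C)CCO | starting material
2 | tert-butyl{[(3R)-3,7-dimethyloct-6-en-1-yl]oxy}diphenylsilane | CC(C)=CCC[C@@H](C)CCO[Si](c1ccccc1)(c1ccccc1)C(C)(C)C | intermediate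
3 | secondary ozonide, 3-{(3R)-5-[(tert-butyldiphenylsilyl)oxy]-3-methylpentyl}-5,5-dimethyl-1,2,4-trioxolane | CC1(C)OOC(CC[C@@H](C)CCO[Si](c2ccccc2)(c2ccccc2)C(C)(C)C)O1 | intermediate
4 | (4R)-6-[(tert-butyldiphenylsilyl)oxy]-4-methylhexanal | O=CCC[C@@H](C)CCO[Si](c1ccccc1)(c1ccccc1)C(C)(C)C | intermediate
5 | (2-bromoprop-2-en-1-yl)trimethylsilane | C=C(Br)C[Si](C)(C)C | starting material
6 | [3-(trimethylsilyl)prop-1-en-2-yl]magnesium bromide | C=C([Mg]Br)C[Si](C)(C)C | intermediate
7 | (6R)-8-[(tert-butyldiphenylsilyl)oxy]-6-methyl-2-[(trimethylsilyl)methyl]oct-1-en-3-ol (both C3 epimers) | C=C(C[Si](C)(C)C)C(O)CC[C@@H](C)CCO[Si](c1ccccc1)(c1ccccc1)C(C)(C)C | intermediate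
8 | 1-ethoxyvinyl ether (mixed ketene acetal) of 7 | C=C(OCC)OC(CC[C@@H](C)CCO[Si](c1ccccc1)(c1ccccc1)C(C)(C)C)C(=C)C[Si](C)(C)C | intermediate
9 | ethyl (4Z,8R)-10-[(tert-butyldiphenylsilyl)oxy]-8-methyl-4-[(trimethylsilyl)methyl]dec-4-enoate | CCOC(=O)CC/C(C[Si](C)(C)C)=C/CC[C@@H](C)CCO[Si](c1ccccc1)(c1ccccc1)C(C)(C)C | intermediate
10 | (4Z,8R)-10-[(tert-butyldiphenylsilyl)oxy]-8-methyl-4-[(trimethylsilyl)methyl]dec-4-enal | O=CCC/C(C[Si](C)(C)C)=C/CC[C@@H](C)CCO[Si](c1ccccc1)(c1ccccc1)C(C)(C)C | intermediate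
11 | (6Z,10R)-12-[(tert-butyldiphenylsilyl)oxy]-2,10-dimethyl-6-[(trimethylsilyl)methyl]dodeca-1,6-dien-3-ol (both C3 epimers) | C=C(C)C(O)CC/C(C[Si](C)(C)C)=C/CC[C@@H](C)CCO[Si](c1ccccc1)(c1ccccc1)C(C)(C)C | intermediate
12 | 1-ethoxyvinyl ether (mixed ketene acetal) of 11 | C=C(OCC)OC(CC/C(C[Si](C)(C)C)=C/CC[C@@H](C)CCO[Si](c1ccccc1)(c1ccccc1)C(C)(C)C)C(C)=C | intermediate
13 | ethyl (4E,8Z,12R)-14-[(tert-butyldiphenylsilyl)oxy]-4,12-dimethyl-8-[(trimethylsilyl)methyl]tetradeca-4,8-dienoate | CCOC(=O)CC/C(C)=C/CC/C(C[Si](C)(C)C)=C/CC[C@@H](C)CCO[Si](c1ccccc1)(c1ccccc1)C(C)(C)C | intermediate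
14 | methyl (6E,10Z,14R)-16-[(tert-butyldiphenylsilyl)oxy]-6,14-dimethyl-3-oxo-10-[(trimethylsilyl)methyl]hexadeca-6,10-dienoate | COC(=O)CC(=O)CC/C(C)=C/CC/C(C[Si](C)(C)C)=C/CC[C@@H](C)CCO[Si](c1ccccc1)(c1ccccc1)C(C)(C)C | intermediate
15 | methyl (6E,10Z,14R)-2-diazo-16-[(tert-butyldiphenylsilyl)oxy]-6,14-dimethyl-3-oxo-10-[(trimethylsilyl)methyl]hexadeca-6,10-dienoate | COC(=O)C(=[N+]=[N-])C(=O)CC/C(C)=C/CC/C(C[Si](C)(C)C)=C/CC[C@@H](C)CCO[Si](c1ccccc1)(c1ccccc1)C(C)(C)C | intermediate
16 | methyl (1S,5S,6S)-6-{(3Z,7R)-9-[(tert-butyldiphenylsilyl)oxy]-7-methyl-3-[(trimethylsilyl)methyl]non-3-en-1-yl}-5-methyl-2-oxobicyclo[3.1.0]hexane-1-carboxylate | COC(=O)[C@]12C(=O)CC[C@@]1(C)[C@@H]2CC/C(C[Si](C)(C)C)=C/CC[C@@H](C)CCO[Si](c3ccccc3)(c3ccccc3)C(C)(C)C | intermediate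
17 | methyl (5R,9R,10R,13R)-15-[(tert-butyldiphenylsilyl)oxy]-3-oxolabd-8(17)-en-19-oate (C4 epimers and enol) | C=C1CC[C@@H]2C(C(=O)OC)C(=O)CC[C@@]2(C)[C@@H]1CC[C@@H](C)CCO[Si](c3ccccc3)(c3ccccc3)C(C)(C)C | intermediate
18 | methyl (4S,5S,9R,10S,13R)-15-[(tert-butyldiphenylsilyl)oxy]-3-oxolabd-8(17)-en-19-oate | C=C1CC[C@@H]2[C@](C)(C(=O)OC)C(=O)CC[C@@]2(C)[C@@H]1CC[C@@H](C)CCO[Si](c3ccccc3)(c3ccccc3)C(C)(C)C | intermediate
19 | methyl (4S,5S,9R,10S,13R)-15-[(tert-butyldiphenylsilyl)oxy]-3-hydroxylabd-8(17)-en-19-oate (C3 epimers) | C=C1CC[C@@H]2[C@](C)(C(=O)OC)C(O)CC[C@@]2(C)[C@@H]1CC[C@@H](C)CCO[Si](c3ccccc3)(c3ccccc3)C(C)(C)C | intermediate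
20 | methyl (4S,5S,9R,10S,13R)-15-[(tert-butyldiphenylsilyl)oxy]-3-[(1H-imidazol-1-ylcarbonothioyl)oxy]labd-8(17)-en-19-oate | C=C1CC[C@@H]2[C@](C)(C(=O)OC)C(OC(=S)n3ccnc3)CC[C@@]2(C)[C@@H]1CC[C@@H](C)CCO[Si](c3ccccc3)(c3ccccc3)C(C)(C)C | intermediate
21 | methyl (4R,5S,9R,10S,13R)-15-[(tert-butyldiphenylsilyl)oxy]labd-8(17)-en-19-oate | C=C1CC[C@@H]2[C@](C)(C(=O)OC)CCC[C@@]2(C)[C@@H]1CC[C@@H](C)CCO[Si](c3ccccc3)(c3ccccc3)C(C)(C)C | intermediate
22 | (4R,5S,9R,10S,13R)-15-[(tert-butyldiphenylsilyl)oxy]labd-8(17)-en-19-ol | C=C1CC[C@@H]2[C@](C)(CO)CCC[C@@]2(C)[C@@H]1CC[C@@H](C)CCO[Si](c3ccccc3)(c3ccccc3)C(C)(C)C | intermediate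
23 | (R)-2-methylbutanoic acid | CC[C@@H](C)C(=O)O | starting material
24 | (4R,5S,9R,10S,13R)-15-[(tert-butyldiphenylsilyl)oxy]labd-8(17)-en-19-yl (2R)-2-methylbutanoate | C=C1CC[C@@H]2[C@](C)(COC(=O)[C@H](C)CC)CCC[C@@]2(C)[C@@H]1CC[C@@H](C)CCO[Si](c3ccccc3)(c3ccccc3)C(C)(C)C | intermediate
25 | (4R,5S,9R,10S,13R)-15-hydroxylabd-8(17)-en-19-yl (2R)-2-methylbutanoate | C=C1CC[C@@H]2[C@](C)(COC(=O)[C@H](C)CC)CCC[C@@]2(C)[C@@H]1CC[C@@H](C)CCO | intermediate
26 | (4R,5S,9R,10S,13R)-15-oxolabd-8(17)-en-19-yl (2R)-2-methylbutanoate | C=C1CC[C@@H]2[C@](C)(COC(=O)[C@H](C)CC)CCC[C@@]2(C)[C@@H]1CC[C@@H](C)CC=O | intermediate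
27 | (4R,5S,9R,10S,13R)-19-{[(2R)-2-methylbutanoyl]oxy}labd-8(17)-en-15-oic acid | C=C1CC[C@@H]2[C@](C)(COC(=O)[C@H](C)CC)CCC[C@@]2(C)[C@@H]1CC[C@@H](C)CC(=O)O | target

**Count and risks**

Total step count: 19. Longest linear sequence: 19 steps (1 → 27); 5 and 23 enter as commercial side components.

Steps most likely to fail:

1. Step 11. What may go wrong: ionisation of the cyclopropane at the other bond of C4 (C4–C5, which leaves the five-membered ring unexpanded), or proton loss from the C10 cation, capture of it by the ester oxygen, or acid-induced loss of the silyl group before ring B closes. The fallback sets out from 16 and comes back at 21. NaBH4 in MeOH should reduce the ring ketone of 16 to the cyclopropyl carbinol F1. SnCl4 with the hindered pyridine in CH2Cl2 at −78 °C should then ionise the carbinol; the cyclopropylcarbinyl-to-homoallyl rearrangement cleaves the same C4–C10 bond (again growth of the five-membered ring to ring A), now pulled by formation of the conjugated C3=C4 enoate, while the allylsilane closes ring B to give the dienoate F2. Conjugate reduction of F2 with LiBH(s-Bu)3 in THF at −78 °C and trapping of the ester enolate with MeI (entry anti to the C10 methyl) should give 21, so that steps 12 to 15 are bypassed.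

2. Step 10. What may go wrong: insufficient facial discrimination by the chiral copper complex, which would deliver the cyclopropane of antipodal ring configuration as a diastereomer that is hard to separate because C13 is remote; carbene dimerisation is a second risk. The fallback sets out from 14 and comes back at 17, and replaces catalyst control by a covalently bound auxiliary. DMAP-catalysed transesterification of 14 with 8-phenylmenthol (whichever antipode leads to the 1S,5S,6S cyclopropane) in toluene at reflux (methanol distilled off) should give the auxiliary β-keto ester F3. Diazo transfer as in step 9 gives the diazo ester F4. Cyclopropanation with achiral Rh2(OAc)4 in CH2Cl2 should then give the auxiliary cyclopropane F5, whose diastereomers can be separated by chromatography because the auxiliary sits next to the new centres. SnCl4 as in step 11 converts F5 into the auxiliary bicyclic β-keto ester F6. Heating F6 with methanol and DMAP in toluene exchanges the auxiliary for methyl through the acylketene and returns 17.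

3. Step 4. What may go wrong: loss of the allylsilane under hot acid, by protodesilylation or by 1,4-elimination of the silyl group and the allylic oxygen to a diene, before the rearrangement is complete. The fallback sets out from 7 and comes back at 10. Acid-free Eschenmoser–Claisen rearrangement of 7 with N,N-dimethylacetamide dimethyl acetal in xylene at 140 °C should give, through the same chair, the amide F7. Cp2Zr(H)Cl in THF at rt should reduce the tertiary amide directly to aldehyde 10, so that step 5 is bypassed.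

**Further compounds**

F1 | step 11 | methyl (1S,5S,6S)-6-{(3Z,7R)-9-[(tert-butyldiphenylsilyl)oxy]-7-methyl-3-[(trimethylsilyl)methyl]non-3-en-1-yl}-2-hydroxy-5-methylbicyclo[3.1.0]hexane-1-carboxylate (C2 epimers) | COC(=O)[C@]12C(O)CC[C@@]1(C)[C@@H]2CC/C(C[Si](C)(C)C)=C/CC[C@@H](C)CCO[Si](c3ccccc3)(c3ccccc3)C(C)(C)C
F2 | step 11 | methyl (5S,9R,10S,13R)-15-[(tert-butyldiphenylsilyl)oxy]labda-3,8(17)-dien-19-oate | C=C1CC[C@@H]2C(C(=O)OC)=CCC[C@@]2(C)[C@@H]1CC[C@@H](C)CCO[Si](c3ccccc3)(c3ccccc3)C(C)(C)C
F3 | step 10 | 8-phenylmenthyl (6E,10Z,14R)-16-[(tert-butyldiphenylsilyl)oxy]-6,14-dimethyl-3-oxo-10-[(trimethylsilyl)methyl]hexadeca-6,10-dienoate (auxiliary stereochemistry not shown in F3–F6) | CC1CCC(C(C)(C)c2ccccc2)C(C1)OC(=O)CC(=O)CC/C(C)=C/CC/C(C[Si](C)(C)C)=C/CC[C@@H](C)CCO[Si](c1ccccc1)(c1ccccc1)C(C)(C)C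
F4 | step 10 | 8-phenylmenthyl (6E,10Z,14R)-2-diazo-16-[(tert-butyldiphenylsilyl)oxy]-6,14-dimethyl-3-oxo-10-[(trimethylsilyl)methyl]hexadeca-6,10-dienoate | CC1CCC(C(C)(C)c2ccccc2)C(C1)OC(=O)C(=[N+]=[N-])C(=O)CC/C(C)=C/CC/C(C[Si](C)(C)C)=C/CC[C@@H](C)CCO[Si](c1ccccc1)(c1ccccc1)C(C)(C)C
F5 | step 10 | 8-phenylmenthyl (1S,5S,6S)-6-{(3Z,7R)-9-[(tert-butyldiphenylsilyl)oxy]-7-methyl-3-[(trimethylsilyl)methyl]non-3-en-1-yl}-5-methyl-2-oxobicyclo[3.1.0]hexane-1-carboxylate | CC1CCC(C(C)(C)c2ccccc2)C(C1)OC(=O)[C@]12C(=O)CC[C@@]1(C)[C@@H]2CC/C(C[Si](C)(C)C)=C/CC[C@@H](C)CCO[Si](c1ccccc1)(c1ccccc1)C(C)(C)C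
F6 | step 10 | 8-phenylmenthyl (5R,9R,10R,13R)-15-[(tert-butyldiphenylsilyl)oxy]-3-oxolabd-8(17)-en-19-oate (C4 epimers and enol) | C=C1CC[C@@H]2C(C(=O)OC3CC(C)CCC3C(C)(C)c3ccccc3)C(=O)CC[C@@]2(C)[C@@H]1CC[C@@H](C)CCO[Si](c1ccccc1)(c1ccccc1)C(C)(C)C
F7 | step 4 | (4Z,8R)-10-[(tert-butyldiphenylsilyl)oxy]-N,N,8-trimethyl-4-[(trimethylsilyl)methyl]dec-4-enamide | CN(C)C(=O)CC/C(C[Si](C)(C)C)=C/CC[C@@H](C)CCO[Si](c1ccccc1)(c1ccccc1)C(C)(C)C
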